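Everything rests on disconnecting the C1–C11 bond of the seven-membered ring (target numbering: C1 and C3 ester carbinols, C4 gem-dimethyl, cyclobutane C5–C6–C11–C10, enone bridge C7(=O)–C8=C9). C11 is a quaternary cyclobutane carbon carrying a methyl next to oxygenated C1, so an exocyclic C11 methylene is its latent form. Hydrogen-atom transfer from an iron hydride converts the methylene into the methyl and a tertiary C11 radical, which closes the seven-membered ring onto C1 of a vinylogous ester and creates C11 and C1 in one operation. The precursor is a verbenone-like bicyclo[3.1.1]heptenone with a C11 exocyclic methylene and, on the inner face of C5 (anti to the enone bridge), the chain C4–C3(=O)–C2=C1–OPMB.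

Key step: step 14

Assumption: the sense of the chiral-amide enolisation of cyclobutanone 9 is assigned by analogy with 4-substituted cyclohexanones and would be confirmed at 11; if it is the opposite, the (S,S)-amide is used with no other change, and enantiomeric purity would be raised by recrystallisation of a later crystalline intermediate if needed.

Step 1
Reactants: 1 but-2-yn-1-ol
Product: 3 (Z)-3-iodobut-2-en-1-ol, via cyclic sodium alkenylaluminate 2 (not isolated)
Conditions: NaAlH2(OCH2CH2OMe)2, THF, 0 °C to rt; then I2, −78 to 0 °C
Reagents that add atoms: iodine, [I][I]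
Why: Hydroxyl-directed trans-hydroalumination of the propargylic alcohol puts aluminium on C3 cis to the CH2O group in a five-membered aluminate, and iodinolysis of the C–Al bond with retention gives the Z vinyl iodide needed for the later ring closure.

Step 2
Reactants: 3 (Z)-3-iodobut-2-en-1-ol
Product: 4 (Z)-3-iodobut-2-enal
Conditions: MnO2, CH2Cl2, rt
Reagents that add atoms: none
Why: MnO2 oxidation of an allylic alcohol is neutral and heterogeneous, so the Z-configured β-iodo enal should form without isomerisation or loss of iodide.

Step 3
Reactants: 5 methyl 2,2-dimethylbut-3-enoate; 6 trichloroacetyl chloride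
Product: 8 methyl 2-(2,2-dichloro-3-oxocyclobutyl)-2-methylpropanoate (racemic), via dichloroketene 7 (not isolated)
Conditions: Zn–Cu couple, POCl3, Et2O, 35 °C
Reagents that add atoms: none
Why: Thermal [2+2] cycloaddition of dichloroketene (from zinc dechlorination of 6) with the monosubstituted alkene joins the ketene carbonyl carbon to the CH2 terminus, so the quaternary substituent ends up at C3 of the cyclobutanone (target C5), and the ester, which has no α-hydrogen, is inert.

Step 4
Reactants: 8 methyl 2-(2,2-dichloro-3-oxocyclobutyl)-2-methylpropanoate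
Product: 9 methyl 2-methyl-2-(3-oxocyclobutyl)propanoate
Conditions: Zn dust, AcOH, rt to 50 °C
Reagents that add atoms: none
Why: Reductive dechlorination by zinc in acetic acid removes both α-chlorines and leaves the Cs-symmetric 3-substituted cyclobutanone, whose two α-methylenes (future C6 and C10) are enantiotopic.

Step 5
Reactants: 9 methyl 2-methyl-2-(3-oxocyclobutyl)propanoate; 4 (Z)-3-iodobut-2-enal
Product: 11 methyl 2-[2-((Z)-1-hydroxy-3-iodobut-2-enyl)-3-oxocyclobutyl]-2-methylpropanoate (ring substituents trans; C7 carbinol epimers), via lithium enolate 10 (not isolated)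
Conditions: (R,R)-bis(1-phenylethyl)amine, n-BuLi, LiCl, THF, −78 °C; then 4, −78 °C; AcOH quench
Reagents that add atoms: none
Why: Enantiotopic-group-selective deprotonation of the 3-substituted cyclobutanone by the chiral lithium amide (LiCl allowing an external quench) gives a non-racemic enolate that undergoes aldol addition to the enal carbonyl on the face anti to the C5 substituent, which fixes C5 and C6 in the absolute sense required; the C7 carbinol centre is formed as a mixture and is erased in step 13.

Step 6
Reactants: 11 aldol adduct
Product: 12 triethylsilyl ether of 11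
Conditions: TESCl, imidazole, DMF, 0 °C
Reagents that add atoms: chlorotriethylsilane, CC[Si](Cl)(CC)CC
Why: Silylation of the secondary alcohol blocks retro-aldol cleavage and carries the C7 oxygen, the future enone carbonyl, through the basic steps that follow.

Step 7
Reactants: 12 triethylsilyl ether of 11
Product: 14 methyl 2-methyl-2-[2-methyl-6-oxo-4-(triethylsilyloxy)bicyclo[3.1.1]hept-2-en-7-yl]propanoate (side chain anti to the C7–C9 bridge), via potassium enolate 13 (not isolated)
Conditions: KN(SiMe3)2, THF, −78 °C; then Pd(PPh3)4 (10 mol%), −78 °C to rt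
Reagents that add atoms: none
Why: Palladium-catalysed intramolecular α-alkenylation of a ketone enolate (oxidative addition into the vinyl iodide, capture of the kinetic C10 enolate, reductive elimination) forms C9–C10 and closes the six-membered ring, which can bridge C6 and C10 only on the face already carrying the C7 arm, so C10 is set and the side chain ends up on the inner position of C5.

Step 8
Reactants: 14 bicyclic ketone
Product: 15 methyl 2-methyl-2-[2-methyl-6-methylidene-4-(triethylsilyloxy)bicyclo[3.1.1]hept-2-en-7-yl]propanoate
Conditions: Ph3PCH3Br, KOt-Bu, toluene, 0 to 50 °C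
Reagents that add atoms: methyltriphenylphosphonium bromide, C[P+](c1ccccc1)(c1ccccc1)c1ccccc1.[Br-]
Why: Wittig methylenation of the strained C11 ketone, whose two α-carbons are bridgeheads so that neither epimerisation nor β-elimination of the silyloxy group can occur; the ylide approaches from the face syn to the C7–C9 bridge and the hindered α-quaternary ester does not react.

Step 9
Reactants: 15 methylidene ester
Product: 16 N-methoxy-N-methyl amide of 15
Conditions: MeNH(OMe)·HCl, i-PrMgCl, THF, −20 °C to rt
Reagents that add atoms: N,O-dimethylhydroxylamine hydrochloride, CNOC.Cl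
Why: Aminolysis of the methyl ester by the chloromagnesium amide (Weinreb amide formation) is placed here because no ketone is present, the ester has no α-hydrogen, and the silyl ether and both alkenes are inert.

Step 10
Reactants: 16 N-methoxy-N-methyl amide
Product: 17 4-methyl-4-[2-methyl-6-methylidene-4-(triethylsilyloxy)bicyclo[3.1.1]hept-2-en-7-yl]pent-1-yn-3-one
Conditions: HC≡CMgBr, THF, 0 °C to rt
Reagents that add atoms: ethynylmagnesium bromide, C#C[Mg]Br
Why: Addition of the alkynyl Grignard reagent to the Weinreb amide stops at the stable magnesium chelate, which releases the ynone only on work-up (Weinreb ketone synthesis).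

Step 11
Reactants: 17 ynone; 18 4-methoxybenzyl alcohol
Product: 19 (E)-β-(4-methoxybenzyloxy) enone, C7 triethylsilyl ether
Conditions: PMe3 (10 mol%), CH2Cl2, 0 °C to rt
Reagents that add atoms: none
Why: Trialkylphosphine-catalysed conjugate addition of the alcohol to the terminal ynone (oxa-Michael addition) should give the E vinylogous ester selectively under neutral conditions.

Step 12
Reactants: 19 vinylogous ester silyl ether
Product: 20 C7 allylic alcohol (C7 epimers)
Conditions: HF·pyridine, pyridine, THF, 0 °C
Reagents that add atoms: none
Why: Fluoride-driven cleavage of the Si–O bond under pyridine buffering removes the triethylsilyl group while the vinylogous ester and the acid-sensitive methylenecyclobutane stay untouched.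

Step 13
Reactants: 20 C7 allylic alcohol
Product: 21 7-[(E)-5-(4-methoxybenzyloxy)-2-methyl-3-oxopent-4-en-2-yl]-4-methyl-6-methylidenebicyclo[3.1.1]hept-3-en-2-one (key-step precursor)
Conditions: MnO2, CH2Cl2, rt
Reagents that add atoms: none
Why: MnO2 oxidises only the allylic C7 alcohol, so both epimers converge on the bridge enone under neutral conditions that spare the vinylogous ester and the 4-methoxybenzyl group; bridgehead C6 cannot enolise, so the β,γ-methylene stays in place.

Step 14
Reactants: 21 key-step precursor
Product: 22 tricyclic enone with C3 ketone and C1 4-methoxybenzyl ether (C11 methyl syn to the C7–C9 bridge)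
Conditions: Fe(acac)3 (20 mol%), PhSiH2(Oi-Pr), i-PrOH, THF, 0.01 M, rt
Reagents that add atoms: none
Why: The iron hydride generated from Fe(acac)3 and the silane delivers a hydrogen atom to the CH2 terminus of the C11 methylene (Markovnikov), which creates the C11 methyl and a tertiary cyclobutyl radical; this nucleophilic radical adds to C1, the β-carbon of the vinylogous ester, and the C2 α-keto radical is then reduced to the enolate and protonated by i-PrOH. The closest known reaction type is the iron-hydride-initiated reductive coupling of unactivated alkenes with Michael acceptors (radical conjugate addition forming a quaternary carbon), here run intramolecularly. The seven-membered ring C11–C1–C2–C3–C4–C5–C6 closes in the 7-endo-trig mode, which is feasible because the inner C5 attachment and the C4 gem-dimethyl group hold C1 directly beneath C11. C11 is set by the tether, since the chain can reach only the inner lobe of the radical and the new methyl is therefore forced onto the outer face, syn to the C7–C9 bridge. C1 is not set by the substrate, because folding the C2–C3 arm beneath C6 (which leads to 22) or beneath C10 (which leads to its C1 epimer) gives near-mirror-image transition states that differ only in the remote C7 carbonyl versus the C9 methyl, so 22 is separated from its epimer by chromatography, the E geometry keeping the ether group outside the new ring in both. The step needs hydrogen-atom transfer to the 1,1-disubstituted alkene only, which is secured because the bridge enone and the carbonyl-conjugated C1=C2 bond are poor hydrogen-atom acceptors and the C11 radical cannot reach the bridge enone without forming a three- or four-membered ring, while PhSiH2(Oi-Pr) in THF/i-PrOH avoids alkoxy exchange at the vinylogous ester and high dilution suppresses intermolecular addition.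

Step 15
Reactants: 22 C1 4-methoxybenzyl ether
Product: 23 tricyclic β-hydroxy ketone (C1 hydroxyl, C3 ketone)
Conditions: DDQ, CH2Cl2, pH 7 buffer, 0 °C
Reagents that add atoms: none
Why: Oxidative cleavage of the 4-methoxybenzyl ether by DDQ through the benzylic oxocarbenium ion frees the C1 hydroxyl under buffered conditions that should not touch the enone or provoke retro-aldol or elimination.

Step 16
Reactants: 23 tricyclic β-hydroxy ketone; 24 3-methylbut-2-enal
Product: 25 C1 3-methylbut-2-enoate with free C3 hydroxyl (1R,3R; O1 and O3 trans)
Conditions: SmI2 (30 mol%, premixed with 24), THF, −10 °C, dark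
Reagents that add atoms: none
Why: Evans–Tishchenko reduction, in which the C1 hydroxyl forms a samarium-bound hemiacetal with the aldehyde and its C–H hydride is delivered intramolecularly to C3 on the face of O1, so the new C3 hydroxyl is trans (1,3-anti) to O1 while O1 emerges as the 3-methylbut-2-enoate, which differentiates the two oxygens in one step.

Step 17
Reactants: 25 hydroxy senecioate; 26 3-methylbutanoyl chloride
Product: 27 CNP0335239.1 (target)
Conditions: pyridine, 4-(dimethylamino)pyridine (cat.), CH2Cl2, 0 °C to rt
Reagents that add atoms: none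
Why: Acylation of the hindered secondary C3 alcohol by the acid chloride under nucleophilic catalysis completes the diester, and the trans-1,3 arrangement on the seven-membered ring disfavours acyl migration from O1.

Compound list
1 | but-2-yn-1-ol | CC#CCO | starting material
2 | cyclic sodium alkenylaluminate from trans-hydroalumination of 1 (Al on C3, chelated to O) | CC1=CCO[Al-]1(OCCOC)OCCOC.[Na+] | intermediate
3 | (Z)-3-iodobut-2-en-1-ol | C/C(I)=C/CO | intermediate
4 | (Z)-3-iodobut-2-enal | C/C(I)=C/C=O | intermediate
5 | methyl 2,2-dimethylbut-3-enoate | COC(=O)C(C)(C)C=C | starting material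
6 | trichloroacetyl chloride | ClC(=O)C(Cl)(Cl)Cl | starting material
7 | dichloroketene | ClC(Cl)=C=O | intermediate
8 | methyl 2-(2,2-dichloro-3-oxocyclobutyl)-2-methylpropanoate (racemic) | COC(=O)C(C)(C)C1CC(=O)C1(Cl)Cl | intermediate
9 | methyl 2-methyl-2-(3-oxocyclobutyl)propanoate | COC(=O)C(C)(C)C1CC(=O)C1 | intermediate
10 | lithium C6=C11 enolate of 9 (non-racemic) | [Li]OC1=C[C@@H](C(C)(C)C(=O)OC)C1 | intermediate
11 | methyl 2-[2-((Z)-1-hydroxy-3-iodobut-2-enyl)-3-oxocyclobutyl]-2-methylpropanoate (ring substituents trans; C7 epimers) | O=C1[C@H](C(O)/C=C(/C)I)[C@@H](C(C)(C)C(=O)OC)C1 | intermediate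
12 | triethylsilyl ether of 11 | O=C1[C@H](C(O[Si](CC)(CC)CC)/C=C(/C)I)[C@@H](C(C)(C)C(=O)OC)C1 | intermediate
13 | potassium C10=C11 enolate of 12 | [K]OC1=C[C@H](C(C)(C)C(=O)OC)[C@H]1C(O[Si](CC)(CC)CC)/C=C(/C)I | intermediate
14 | methyl 2-methyl-2-[2-methyl-6-oxo-4-(triethylsilyloxy)bicyclo[3.1.1]hept-2-en-7-yl]propanoate (side chain anti to the three-carbon bridge; C7 epimers) | O=C1[C@@H]2C(O[Si](CC)(CC)CC)C=C(C)[C@H]1[C@@H]2C(C)(C)C(=O)OC | intermediate
15 | methyl 2-methyl-2-[2-methyl-6-methylidene-4-(triethylsilyloxy)bicyclo[3.1.1]hept-2-en-7-yl]propanoate | C=C1[C@@H]2C(O[Si](CC)(CC)CC)C=C(C)[C@H]1[C@@H]2C(C)(C)C(=O)OC | intermediate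
16 | N-methoxy-N-methyl amide of 15 | C=C1[C@@H]2C(O[Si](CC)(CC)CC)C=C(C)[C@H]1[C@@H]2C(C)(C)C(=O)N(C)OC | intermediate
17 | 4-methyl-4-[2-methyl-6-methylidene-4-(triethylsilyloxy)bicyclo[3.1.1]hept-2-en-7-yl]pent-1-yn-3-one | C=C1[C@@H]2C(O[Si](CC)(CC)CC)C=C(C)[C@H]1[C@@H]2C(C)(C)C(=O)C#C | intermediate
18 | 4-methoxybenzyl alcohol | COc1ccc(CO)cc1 | starting material
19 | (E)-β-(4-methoxybenzyloxy) enone, C7 triethylsilyl ether | C=C1[C@@H]2C(O[Si](CC)(CC)CC)C=C(C)[C@H]1[C@@H]2C(C)(C)C(=O)/C=C/OCc1ccc(OC)cc1 | intermediate
20 | (E)-β-(4-methoxybenzyloxy) enone, C7 allylic alcohol (C7 epimers) | C=C1[C@@H]2C(O)C=C(C)[C@H]1[C@@H]2C(C)(C)C(=O)/C=C/OCc1ccc(OC)cc1 | intermediate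
21 | 7-[(E)-5-(4-methoxybenzyloxy)-2-methyl-3-oxopent-4-en-2-yl]-4-methyl-6-methylidenebicyclo[3.1.1]hept-3-en-2-one (key-step precursor) | C=C1[C@@H]2C(=O)C=C(C)[C@H]1[C@@H]2C(C)(C)C(=O)/C=C/OCc1ccc(OC)cc1 | intermediate
22 | tricyclic enone with C3 ketone and C1 4-methoxybenzyl ether (key-step product) | COc1ccc(cc1)CO[C@@H]2CC(=O)C(C)(C)[C@@H]3[C@H]4C(=O)C=C(C)[C@@H]3[C@]42C | intermediate
23 | tricyclic β-hydroxy ketone (C1 hydroxyl, C3 ketone) | O[C@@H]2CC(=O)C(C)(C)[C@@H]3[C@H]4C(=O)C=C(C)[C@@H]3[C@]42C | intermediate
24 | 3-methylbut-2-enal | CC(C)=CC=O | starting material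
25 | C1 3-methylbut-2-enoate, C3 alcohol | CC(C)=CC(=O)O[C@@H]1C[C@@H](O)C(C)(C)[C@@H]2[C@H]3C(=O)C=C(C)[C@@H]2[C@]31C | intermediate
26 | 3-methylbutanoyl chloride | CC(C)CC(=O)Cl | starting material
27 | CNP0335239.1 | CC(C)=CC(=O)O[C@@H]1C[C@@H](OC(=O)CC(C)C)C(C)(C)[C@@H]2[C@H]3C(=O)C=C(C)[C@@H]2[C@]31C | target

Total steps: 17. Longest linear sequence: 15 (steps 3 to 17; steps 1 and 2 supply aldehyde 4).

Steps most likely to fail

1. Step 14, the radical closure. The closure has no built-in facial preference at C1, so a large share of the material may emerge as the C1 epimer. The fallback sets out from 22 as obtained before separation, that is, together with its C1 epimer, or from the unwanted epimer alone. DBU in toluene at 80 °C removes 4-methoxybenzyl alcohol by E1cB elimination and gives the tricyclic cyclohept-2-enone F1, in which C1 is no longer stereogenic. Copper-catalysed conjugate borylation (CuCl, NaOt-Bu, a Josiphos-type bisphosphine of the hand that places boron on the C6-side face, B2pin2, MeOH, THF) should then add boron to C1 under catalyst control, because the substrate itself exerts no bias, and gives the C1 pinacol boronate F2; the β,β-disubstituted bridge enone is the less reactive acceptor. NaBO3 oxidises the C–B bond with retention, and the fallback comes back to the route at 23.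

2. Step 7, the palladium ring closure. The enolate may equilibrate to C6 and expel the β-silyloxy group, or reductive elimination to the strained bicycle may be too slow and give protodehalogenation. The fallback sets out from 9. The same chiral-amide aldol reaction, now with but-2-ynal, gives the propargylic aldol adduct F3, and TESCl with imidazole gives its silyl ether F4. KN(SiMe3)2 and TBSCl give the C10=C11 silyl enol ether F5. (Ph3P)AuCl with AgNTf2 in CH2Cl2/MeOH then brings about 6-endo-dig carbocyclisation of the silyl enol ether onto the gold-activated alkyne; this forms C9–C10, the 5-exo alternative would need a bicyclo[2.1.1]hexane, and protodeauration places hydrogen on C8. The fallback comes back to the route at 14.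

3. Step 16, the Evans–Tishchenko reduction. The conjugated aldehyde may turn over poorly as hydride donor (little hemiacetal, competing pinacol coupling or reduction of the enal by SmI2), or the ring may not present O1 axially for hydride delivery. The fallback sets out from 22. (S)-1-Methyl-3,3-diphenyltetrahydro-1H,3H-pyrrolo[1,2-c][1,3,2]oxazaborole (CBS catalyst) with BH3·SMe2 reduces the C3 ketone under reagent control, with the tert-alkyl C4 as the large group, which should give 3R; the C7 enone is reduced as well, giving the diol F6. MnO2 re-oxidises only the allylic C7 alcohol and gives the hydroxy enone F7. 3-Methylbutanoyl chloride with pyridine and 4-(dimethylamino)pyridine gives the C3 ester F8, and DDQ frees the C1 alcohol F9. 3-Methylbut-2-enoyl chloride with pyridine and 4-(dimethylamino)pyridine acylates O1, and the fallback comes back to the route at 27.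

Further compounds
F1 | step 14 | tricyclic cyclohept-2-enone (C1=C2 conjugated to the C3 ketone) | C1=CC(=O)C(C)(C)[C@@H]2[C@H]3C(=O)C=C(C)[C@@H]2[C@]31C
F2 | step 14 | C1 pinacol boronate of the tricyclic diketone | CC1(C)OB(OC1(C)C)[C@@H]2CC(=O)C(C)(C)[C@@H]3[C@H]4C(=O)C=C(C)[C@@H]3[C@]42C
F3 | step 7 | methyl 2-[2-(1-hydroxybut-2-ynyl)-3-oxocyclobutyl]-2-methylpropanoate (ring substituents trans) | O=C1[C@H](C(O)C#CC)[C@@H](C(C)(C)C(=O)OC)C1
F4 | step 7 | triethylsilyl ether of F3 | O=C1[C@H](C(O[Si](CC)(CC)CC)C#CC)[C@@H](C(C)(C)C(=O)OC)C1
F5 | step 7 | C10=C11 tert-butyldimethylsilyl enol ether of F4 | CC(C)(C)[Si](C)(C)OC1=C[C@H](C(C)(C)C(=O)OC)[C@H]1C(O[Si](CC)(CC)CC)C#CC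
F6 | step 16 | C1 4-methoxybenzyl ether with C3 (3R) and C7 hydroxyls | COc1ccc(cc1)CO[C@@H]2C[C@@H](O)C(C)(C)[C@@H]3[C@H]4C(O)C=C(C)[C@@H]3[C@]42C
F7 | step 16 | C1 4-methoxybenzyl ether with C3 hydroxyl and C7 enone | COc1ccc(cc1)CO[C@@H]2C[C@@H](O)C(C)(C)[C@@H]3[C@H]4C(=O)C=C(C)[C@@H]3[C@]42C
F8 | step 16 | C1 4-methoxybenzyl ether, C3 3-methylbutanoate | COc1ccc(cc1)CO[C@@H]2C[C@@H](OC(=O)CC(C)C)C(C)(C)[C@@H]3[C@H]4C(=O)C=C(C)[C@@H]3[C@]42C
F9 | step 16 | C1 alcohol, C3 3-methylbutanoate | O[C@@H]2C[C@@H](OC(=O)CC(C)C)C(C)(C)[C@@H]3[C@H]4C(=O)C=C(C)[C@@H]3[C@]42C
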